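**Retrosynthetic overview**

1. Target ⇐ (Z)-2-(2-bromoethylidene)cyclohexanol (C–OH → C–Cl with inversion) ⇐ vinyl oxirane (SN2' opening by bromide creates CH2Br and the Z alkene).
2. Vinyl oxirane ⇐ 1-vinylcyclohexene ⇐ 4-bromo-2-chloro-3,3-dimethylcyclohexanone (vinyl addition, dehydration, reagent-controlled epoxidation).
3. Key disconnection: the C5–C6 bond of that ketone, made by 6-endo bromine-atom-transfer radical cyclisation of an acyclic bromomethyl ketone. The α-halo ketone acts as an enolonium equivalent, so the ketone α-carbon is joined to the terminal alkene carbon (two donor carbons) while Br is delivered to the neopentyl carbon.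
4. Bromomethyl ketone ⇐ (R)-2-chloro-3,3-dimethylpent-4-enal + LiCH2Br (from CH2Br2) ⇐ organocatalytic α-chlorination ⇐ methyl 3,3-dimethylpent-4-enoate.
5. Ring order: the cyclohexane (the only carbocycle) is closed in step 5; a transient oxirane is made in step 8 and opened in step 9.

Assumption: the SMILES is taken as drawn, i.e. (2S,3Z,4S,6S)-6-bromo-3-(2-bromoethylidene)-2,4-dichloro-1,1-dimethylcyclohexane (Br trans to both Cl, the two Cl cis, CH2Br on the side of the CHCl next to CMe2).

**Route**

Step 1
Reactants: 1 methyl 3,3-dimethylpent-4-enoate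
Product: 2 3,3-dimethylpent-4-enal
Conditions: i-Bu2AlH (1.05 equiv), CH2Cl2, −78 °C; then H2O work-up
Reagents that add atoms: none
Why: Partial reduction of an ester with i-Bu2AlH at −78 °C (DIBAL-H ester-to-aldehyde reduction) stops at the aluminium hemiacetal, which releases the aldehyde on work-up; no stereocentre is formed.

Step 2
Reactants: 2 3,3-dimethylpent-4-enal
Product: 3 (2R)-2-chloro-3,3-dimethylpent-4-enal
Conditions: NCS (1.3 equiv), (2S,5S)-2,5-diphenylpyrrolidine (10 mol %), CH2Cl2, 0 °C → rt; used crude
Reagents that add atoms: N-chlorosuccinimide, ClN1C(=O)CCC1=O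
Why: Enamine-catalysed α-chlorination of aldehydes (Jørgensen type, tolerant of the β-quaternary 3,3-dimethylbutanal pattern) delivers Cl+ to one enamine face and sets C2 as R, the catalyst antipode being the one opposite to that which gives the S series.

Step 3
Reactants: 3 (2R)-2-chloro-3,3-dimethylpent-4-enal; 4 dibromomethane
Product: 5 (3R)-1-bromo-3-chloro-4,4-dimethylhex-5-en-2-ol (C2 epimers, anti bromo chlorohydrin major)
Conditions: CH2Br2 (1.5 equiv), n-BuLi (1.3 equiv, added last), THF, −78 °C; AcOH quench at −78 °C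
Reagents that add atoms: none
Why: Bromomethyllithium made in situ by Br/Li exchange (halomethyllithium carbenoid addition) is an umpoled one-carbon donor that adds to the aldehyde, the cold acidic quench prevents epoxide closure, and the new carbinol centre (polar Felkin–Anh, anti major) is removed in step 4.

Step 4
Reactants: 5 (3R)-1-bromo-3-chloro-4,4-dimethylhex-5-en-2-ol
Product: 6 (3R)-1-bromo-3-chloro-4,4-dimethylhex-5-en-2-one
Conditions: Dess–Martin periodinane (1,1,1-triacetoxy-1,1-dihydro-1,2-benziodoxol-3(1H)-one, 1.2 equiv), CH2Cl2, 0 °C → rt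
Reagents that add atoms: none
Why: Dess–Martin oxidation of the secondary alcohol is mild enough to leave the enolisable α-chloro stereocentre and both halides intact; no stereocentre is created.

Step 5
Reactants: 6 (3R)-1-bromo-3-chloro-4,4-dimethylhex-5-en-2-one
Product: 7 (2R,4S)-4-bromo-2-chloro-3,3-dimethylcyclohexan-1-one (Br trans to Cl)
Conditions: CuBr (10 mol %), tris(2-pyridylmethyl)amine (10 mol %), degassed 1,2-dichloroethane (0.02 M), 40 °C
Reagents that add atoms: none
Why: Copper-catalysed atom-transfer radical cyclisation (Kharasch type) in which the bromomethyl ketone serves as an enolonium (a2) equivalent: its electrophilic α-keto radical attacks the terminal carbon of the unactivated vinyl group (two innately nucleophilic carbons) in the 6-endo mode preferred by 2-oxohex-5-enyl radicals and reinforced by the gem-dimethyl group, and the resulting secondary radical takes bromine from CuBr2(TPMA) on the face anti to the α-chlorine, avoiding a 1,3-diaxial Br/Cl contact and setting C4 trans to C2.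

Step 6
Reactants: 7 (2R,4S)-4-bromo-2-chloro-3,3-dimethylcyclohexan-1-one; 8 vinylmagnesium bromide
Product: 9 (1R,2R,4S)-4-bromo-2-chloro-1-ethenyl-3,3-dimethylcyclohexan-1-ol (OH cis to Cl)
Conditions: CH2=CHMgBr (1.5 equiv), CeCl3 (1.5 equiv), THF, −78 °C; then AcOH, −78 °C
Reagents that add atoms: none
Why: Organocerium 1,2-addition (Imamoto conditions) to the hindered, enolisable α-chloro ketone avoids enolisation and epimerisation, the vinyl group entering anti to the C–Cl bond (polar Felkin–Anh) to give mainly the alcohol with OH cis to Cl; this carbinol centre disappears in step 7.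

Step 7
Reactants: 9 (1R,2R,4S)-4-bromo-2-chloro-1-ethenyl-3,3-dimethylcyclohexan-1-ol
Product: 10 (4S,6S)-4-bromo-6-chloro-1-ethenyl-5,5-dimethylcyclohex-1-ene
Conditions: Martin sulfurane Ph2S[OC(CF3)2Ph]2 (1.5 equiv), CH2Cl2, 0 °C → rt
Reagents that add atoms: none
Why: Martin sulfurane dehydration of a tertiary alcohol goes through the vinyl-stabilised tertiary cation (E1-like) and removes a proton from the unhindered ring CH2 rather than from the CHCl flanked by the quaternary carbon, giving the conjugated 1-vinylcyclohexene without touching the two halogen stereocentres.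

Step 8
Reactants: 10 (4S,6S)-4-bromo-6-chloro-1-ethenyl-5,5-dimethylcyclohex-1-ene
Product: 11 (1R,2R,4S,6R)-4-bromo-2-chloro-1-ethenyl-3,3-dimethyl-7-oxabicyclo[4.1.0]heptane (oxirane O cis to Br, trans to Cl)
Conditions: D-fructose-derived Shi ketone (1,2:4,5-di-O-isopropylidene-β-D-erythro-2,3-hexodiulo-2,6-pyranose, 30 mol %), KHSO5 (as Oxone), K2CO3, Bu4NHSO4 (cat.), MeCN–dimethoxymethane–aqueous buffer (pH about 10.5), 0 °C
Reagents that add atoms: potassium peroxymonosulfate (KHSO5), [K+].[O-]S(=O)(=O)OO
Why: Shi asymmetric epoxidation (chiral dioxirane) is chemoselective for the more electron-rich trisubstituted ring alkene of a conjugated diene and is reagent-controlled: by analogy with 1-arylcyclohexenes (spiro transition state) the D-fructose-derived ketone delivers oxygen to the face cis to Br and anti to the allylic C–Cl bond, setting C1 and C6.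

Step 9
Reactants: 11 (1R,2R,4S,6R)-4-bromo-2-chloro-1-ethenyl-3,3-dimethyl-7-oxabicyclo[4.1.0]heptane
Product: 12 (1R,2Z,3S,5S)-5-bromo-2-(2-bromoethylidene)-3-chloro-4,4-dimethylcyclohexan-1-ol
Conditions: LiBr (3 equiv), CuBr (10 mol %), AcOH (1.5 equiv), THF, −20 °C
Reagents that add atoms: lithium bromide, [Li+].[Br-]
Why: Copper-assisted SN2' (1,4) opening of a vinyl oxirane by bromide, the reaction type of the E-selective 1,4-hydrohalogenation of isoprene monoxide: bromide attacks the vinyl terminus and the allylic C–O bond breaks with CH2Br anti to the carbinol carbon, because the in-plane (equatorial) C–O bond on that side would suffer A(1,3) strain whereas the CHCl side presents only H (Cl axial), so the alkene forms Z and the carbinol keeps its configuration.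

Step 10
Reactants: 12 (1R,2Z,3S,5S)-5-bromo-2-(2-bromoethylidene)-3-chloro-4,4-dimethylcyclohexan-1-ol
Product: 13 (2S,3Z,4S,6S)-6-bromo-3-(2-bromoethylidene)-2,4-dichloro-1,1-dimethylcyclohexane (target)
Conditions: PPh3 (1.2 equiv, added last), hexachloroacetone (2 equiv), CH2Cl2, −30 → 0 °C, 20 min
Reagents that add atoms: hexachloroacetone, ClC(Cl)(Cl)C(=O)C(Cl)(Cl)Cl
Why: Appel-type deoxychlorination of an allylic alcohol with PPh3/hexachloroacetone is an SN2 displacement of the alkoxyphosphonium ion with inversion and without allylic transposition, turning the equatorial (1R) alcohol into the axial chloride cis to the other chlorine, i.e. the (4S) centre of the target.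

**Compound list**

1 | methyl 3,3-dimethylpent-4-enoate | COC(=O)CC(C)(C)C=C | starting material
2 | 3,3-dimethylpent-4-enal | O=CCC(C)(C)C=C | intermediate
3 | (2R)-2-chloro-3,3-dimethylpent-4-enal | O=C[C@H](Cl)C(C)(C)C=C | intermediate
4 | dibromomethane | BrCBr | starting material
5 | (3R)-1-bromo-3-chloro-4,4-dimethylhex-5-en-2-ol (C2 epimers) | OC(CBr)[C@H](Cl)C(C)(C)C=C | intermediate
6 | (3R)-1-bromo-3-chloro-4,4-dimethylhex-5-en-2-one | O=C(CBr)[C@H](Cl)C(C)(C)C=C | intermediate
7 | (2R,4S)-4-bromo-2-chloro-3,3-dimethylcyclohexan-1-one | CC1(C)[C@@H](Br)CCC(=O)[C@@H]1Cl | intermediate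
8 | vinylmagnesium bromide | C=C[Mg]Br | starting material
9 | (1R,2R,4S)-4-bromo-2-chloro-1-ethenyl-3,3-dimethylcyclohexan-1-ol | CC1(C)[C@@H](Br)CC[C@@](O)(C=C)[C@@H]1Cl | intermediate
10 | (4S,6S)-4-bromo-6-chloro-1-ethenyl-5,5-dimethylcyclohex-1-ene | CC1(C)[C@@H](Br)CC=C(C=C)[C@@H]1Cl | intermediate
11 | (1R,2R,4S,6R)-4-bromo-2-chloro-1-ethenyl-3,3-dimethyl-7-oxabicyclo[4.1.0]heptane | CC1(C)[C@@H](Br)C[C@H]2O[C@@]2(C=C)[C@@H]1Cl | intermediate
12 | (1R,2Z,3S,5S)-5-bromo-2-(2-bromoethylidene)-3-chloro-4,4-dimethylcyclohexan-1-ol | CC1(C)[C@@H](Br)C[C@@H](O)/C(=C/CBr)[C@@H]1Cl | intermediate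
13 | (2S,3Z,4S,6S)-6-bromo-3-(2-bromoethylidene)-2,4-dichloro-1,1-dimethylcyclohexane | CC1(C)[C@@H](Br)C[C@H](Cl)/C(=C/CBr)[C@@H]1Cl | target

**Step count and risks**

Total steps: 10. Longest linear sequence: 10 (from 1 to 13).

The three steps most likely to fail:

Step 5 (bromine transfer to the hindered radical may be slow, or the bromine may enter cis to chlorine). The fallback sets out from 6 and comes back at 7. It replaces atom transfer by a degenerative xanthate-transfer cyclisation followed by a separate radical bromination. The primary bromide of 6 is displaced with potassium O-ethyl xanthate (acetone, 0 °C) to give S-[(3R)-3-chloro-4,4-dimethyl-2-oxohex-5-en-1-yl] O-ethyl carbonodithioate F1. Dilauroyl peroxide in refluxing 1,2-dichloroethane then closes the ring by 6-endo xanthate transfer to O-ethyl S-[(3R)-3-chloro-2,2-dimethyl-4-oxocyclohexyl] carbonodithioate F2 (C1 epimers). Radical xanthate-to-bromide exchange with ethyl 2-bromo-2-methylpropanoate and dilauroyl peroxide converts F2 into 7, with bromine again entering trans to chlorine.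

Step 9 (1,2- versus 1,4-opening and E/Z control). The fallback sets out from 11 and comes back at 12. It fixes the geometry thermodynamically at the enone stage and sets the carbinol by reagent control. 11 is opened with HBr (Et2O, −30 °C) without regard to geometry, giving 12 mixed with (1R,2E,3S,5S)-5-bromo-2-(2-bromoethylidene)-3-chloro-4,4-dimethylcyclohexan-1-ol F3. Dess–Martin oxidation of the mixture gives (2Z,3S,5S)-5-bromo-2-(2-bromoethylidene)-3-chloro-4,4-dimethylcyclohexan-1-one F4 and (2E,3S,5S)-5-bromo-2-(2-bromoethylidene)-3-chloro-4,4-dimethylcyclohexan-1-one F5. LiBr with a trace of HBr in acetone converts F5 into F4 by reversible SN2' addition–elimination of bromide, F4 being favoured because its CH2Br lies anti to the carbonyl oxygen. Corey–Bakshi–Shibata reduction ((S)-2-methyl-CBS-oxazaborolidine, BH3·SMe2, −30 °C) of F4 returns 12.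

Step 10 (chloride exchange at, or phosphine attack on, the primary allylic bromide; SN2' leakage). The fallback sets out from 11 and comes back at 13. The bromide is introduced last. 11 is opened with LiCl, CuCl (cat.) and AcOH to (1R,2Z,3S,5S)-5-bromo-3-chloro-2-(2-chloroethylidene)-4,4-dimethylcyclohexan-1-ol F6. PPh3/hexachloroacetone converts F6 with inversion into (2S,3Z,4S,6S)-6-bromo-2,4-dichloro-3-(2-chloroethylidene)-1,1-dimethylcyclohexane F7. A Finkelstein exchange (NaBr, acetone, 50 °C) then replaces only the primary allylic chloride of F7 to give 13.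

**Further compounds**

F1 | step 5 | S-[(3R)-3-chloro-4,4-dimethyl-2-oxohex-5-en-1-yl] O-ethyl carbonodithioate | CCOC(=S)SCC(=O)[C@H](Cl)C(C)(C)C=C
F2 | step 5 | O-ethyl S-[(3R)-3-chloro-2,2-dimethyl-4-oxocyclohexyl] carbonodithioate (C1 epimers) | CCOC(=S)SC1CCC(=O)[C@H](Cl)C1(C)C
F3 | step 9 | (1R,2E,3S,5S)-5-bromo-2-(2-bromoethylidene)-3-chloro-4,4-dimethylcyclohexan-1-ol | CC1(C)[C@@H](Br)C[C@@H](O)/C(=C\CBr)[C@@H]1Cl
F4 | step 9 | (2Z,3S,5S)-5-bromo-2-(2-bromoethylidene)-3-chloro-4,4-dimethylcyclohexan-1-one | CC1(C)[C@@H](Br)CC(=O)/C(=C/CBr)[C@@H]1Cl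
F5 | step 9 | (2E,3S,5S)-5-bromo-2-(2-bromoethylidene)-3-chloro-4,4-dimethylcyclohexan-1-one | CC1(C)[C@@H](Br)CC(=O)/C(=C\CBr)[C@@H]1Cl
F6 | step 10 | (1R,2Z,3S,5S)-5-bromo-3-chloro-2-(2-chloroethylidene)-4,4-dimethylcyclohexan-1-ol | CC1(C)[C@@H](Br)C[C@@H](O)/C(=C/CCl)[C@@H]1Cl
F7 | step 10 | (2S,3Z,4S,6S)-6-bromo-2,4-dichloro-3-(2-chloroethylidene)-1,1-dimethylcyclohexane | CC1(C)[C@@H](Br)C[C@H](Cl)/C(=C/CCl)[C@@H]1Cl
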